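The central benzene (ring B; C1 arylethyl, C2 benzyl, C3 OH, C4 H, C5 OMe, C6 H) carries its two oxygens meta to each other. It is therefore unravelled to a cyclohexane-1,3-dione and cut at C1–C6 and C4–C5. A single base-mediated operation welds dimethyl malonate (C5, C6) onto an acyclic α-benzyl methyl enone that already holds C1–C4 and both benzyl-protected side chains: conjugate addition at C1, then Claisen closure of methyl carbon C4 onto an ester. The ester surviving at C6 sits ortho to O5 and para to O3. After aromatisation its hydrogen bond to O5–H lets O3 be masked first and O5 methylated later.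

Key step: step 4

Assumption: the target has no stereocentre, so the enone geometry and the relative configuration of the cyclohexanedione intermediates do not affect the outcome. The ring B locants above are used throughout; ring A is the 4-oxygenated benzyl arene and ring C the 3-oxygenated arene of the ethyl chain.

Step 1
Reactants: 1 diethyl (2-oxopropyl)phosphonate; 2 4-(benzyloxy)benzyl chloride
Product: 3 diethyl {1-[4-(benzyloxy)phenyl]-3-oxobutan-2-yl}phosphonate (racemic)
Conditions: NaH, THF–DMF, 0 °C; then 2, NaI (cat.), 50 °C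
Reagents that add atoms: none
Why: SN2 C-alkylation of the doubly stabilised sodium β-ketophosphonate carbanion by a benzylic halide activated in situ by iodide exchange (Finkelstein), with 1 in slight excess to suppress dialkylation; the new stereocentre is racemic and vanishes in step 3.

Step 2
Reactants: 4 1-(benzyloxy)-3-iodobenzene; 5 prop-2-en-1-ol
Product: 6 3-[3-(benzyloxy)phenyl]propanal
Conditions: Pd(OAc)2 (cat.), Bu4NCl, NaHCO3, DMF, 45 °C
Reagents that add atoms: none
Why: Jeffery-type Mizoroki–Heck arylation of allyl alcohol, in which the aryl group is delivered to the terminal alkene carbon, β-hydride elimination runs toward the carbinol carbon and tautomerisation gives the saturated aldehyde directly, all under conditions that do not touch an aryl benzyl ether.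

Step 3
Reactants: 3 diethyl {1-[4-(benzyloxy)phenyl]-3-oxobutan-2-yl}phosphonate; 6 3-[3-(benzyloxy)phenyl]propanal
Product: 7 (E)-3-[4-(benzyloxy)benzyl]-6-[3-(benzyloxy)phenyl]hex-3-en-2-one
Conditions: NaH, THF, 0 °C; then 6, 0 °C to 45 °C
Reagents that add atoms: none
Why: Horner–Wadsworth–Emmons olefination with a preformed α-substituted β-ketophosphonate anion, so that no free base meets the enolisable aldehyde; equilibration of the adducts favours the E alkene (acetyl anti to the chain), and any Z isomer can be carried on because both geometries give the same adduct in step 4.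

Step 4
Reactants: 7 (E)-3-[4-(benzyloxy)benzyl]-6-[3-(benzyloxy)phenyl]hex-3-en-2-one; 8 dimethyl malonate
Product: 10 methyl 3-[4-(benzyloxy)benzyl]-2-{2-[3-(benzyloxy)phenyl]ethyl}-4,6-dioxocyclohexane-1-carboxylate (mixture of diastereomers), via Michael adduct 9 (not isolated)
Conditions: NaOMe (1.3 equiv), 8 (1.5 equiv), dry MeOH, reflux; then cold 1 M HCl
Reagents that add atoms: none
Why: Methoxide forms the malonate anion, which adds reversibly to the β-carbon C1 of 7 to give 9; proton exchange then supplies the methyl-side ketone enolate, whose carbon C4 acylates on one malonate ester (C5) with loss of methoxide. The closest known reaction type is the Michael–Claisen (Dieckmann-like) annulation of methyl enones with malonates used for 5-alkylresorcinols, which also tolerates an α-alkyl group on the enone. Ring B closes in a favoured 6-(enolendo)-exo-trig mode. C1, C2 and C6 become stereocentres with no control beyond base equilibration at C2 and C6, which does not matter because step 5 flattens all three. The step needs 1,4- rather than 1,2-attack and acylation rather than aldol closure: the soft, reversible donor secures the first, and in 9 the only electrophiles within reach of the C4 enolate are esters, while the alternative C2 enolate could only form a four-membered ring. Deprotonation of 10 at C4 to its delocalised β-diketonate is the thermodynamic sink that pulls the unfavourable addition to the trisubstituted alkene forward, and it also allows 10 to be separated from neutral material by base extraction.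

Step 5
Reactants: 10 methyl 3-[4-(benzyloxy)benzyl]-2-{2-[3-(benzyloxy)phenyl]ethyl}-4,6-dioxocyclohexane-1-carboxylate
Product: 12 methyl 5-[4-(benzyloxy)benzyl]-6-{2-[3-(benzyloxy)phenyl]ethyl}-2,4-dihydroxybenzoate, via bromodione 11 (not isolated)
Conditions: Br2 (1.0 equiv, dropwise), DMF, 0 °C, dark; then 80 °C
Reagents that add atoms: none
Why: Halogenation–dehydrohalogenation aromatisation of a dihydroresorcylate, in which the enolised β-diketone takes up the single equivalent of Br2 far faster than the aryl ether rings and, on warming in DMF (which levels the acidity of the HBr), 11 loses HBr and tautomerises to the benzenoid resorcylate with the ester retained at this temperature.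

Step 6
Reactants: 12 methyl 5-[4-(benzyloxy)benzyl]-6-{2-[3-(benzyloxy)phenyl]ethyl}-2,4-dihydroxybenzoate
Product: 13 methyl 4-(benzyloxy)-5-[4-(benzyloxy)benzyl]-6-{2-[3-(benzyloxy)phenyl]ethyl}-2-hydroxybenzoate
Conditions: BnBr (1.05 equiv), K2CO3 (1.2 equiv), acetone, reflux
Reagents that add atoms: benzyl bromide, BrCc1ccccc1
Why: Williamson etherification under weak base tells the two phenols apart, since O3–H (para to the ester) is the more acidic and free one whereas O5–H is tied up in a six-membered hydrogen bond to the ester carbonyl, so one equivalent of halide goes to O3.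

Step 7
Reactants: 13 methyl 4-(benzyloxy)-5-[4-(benzyloxy)benzyl]-6-{2-[3-(benzyloxy)phenyl]ethyl}-2-hydroxybenzoate
Product: 15 3-(benzyloxy)-4-[4-(benzyloxy)benzyl]-5-{2-[3-(benzyloxy)phenyl]ethyl}phenol, via salicylic acid 14 (not isolated)
Conditions: KOH (excess), DMSO–H2O, 100 °C; 1 M HCl, 0 °C; crude acid in DMF, 120 °C
Reagents that add atoms: none
Why: Forcing alkaline ester hydrolysis overcomes the di-ortho-substituted benzoate, and acid 14, with O5–H ortho and O3 para to the carboxyl group, undergoes the thermal protodecarboxylation (ipso protonation at C6) typical of 6-alkyl-β-resorcylic acids, benzyl aryl ethers being inert to both operations.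

Step 8
Reactants: 15 3-(benzyloxy)-4-[4-(benzyloxy)benzyl]-5-{2-[3-(benzyloxy)phenyl]ethyl}phenol
Product: 16 1-(benzyloxy)-2-[4-(benzyloxy)benzyl]-3-{2-[3-(benzyloxy)phenyl]ethyl}-5-methoxybenzene
Conditions: MeI, K2CO3, DMF, rt
Reagents that add atoms: iodomethane, CI
Why: Williamson O-methylation of the only free phenol, O5–H, which is unhindered and no longer chelated once the ester is gone.

Step 9
Reactants: 16 1-(benzyloxy)-2-[4-(benzyloxy)benzyl]-3-{2-[3-(benzyloxy)phenyl]ethyl}-5-methoxybenzene
Product: 17 IN1159, 2-(4-hydroxybenzyl)-3-[2-(3-hydroxyphenyl)ethyl]-5-methoxyphenol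
Conditions: H2 (1 atm), Pd/C (10 wt%), EtOAc–MeOH, rt
Reagents that add atoms: none
Why: Catalytic hydrogenolysis cleaves the three benzylic C–O bonds in one neutral operation, while the aryl methyl ether, the diarylmethane C–C bond and the arenes are not attacked at one atmosphere and room temperature.

Compound list
1 | diethyl (2-oxopropyl)phosphonate | CCOP(=O)(CC(C)=O)OCC | starting material
2 | 4-(benzyloxy)benzyl chloride | ClCc1ccc(OCc2ccccc2)cc1 | starting material
3 | diethyl {1-[4-(benzyloxy)phenyl]-3-oxobutan-2-yl}phosphonate (racemic) | CCOP(=O)(OCC)C(Cc1ccc(OCc2ccccc2)cc1)C(C)=O | intermediate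
4 | 1-(benzyloxy)-3-iodobenzene | Ic1cccc(OCc2ccccc2)c1 | starting material
5 | prop-2-en-1-ol (allyl alcohol) | C=CCO | starting material
6 | 3-[3-(benzyloxy)phenyl]propanal | O=CCCc1cccc(OCc2ccccc2)c1 | intermediate
7 | (E)-3-[4-(benzyloxy)benzyl]-6-[3-(benzyloxy)phenyl]hex-3-en-2-one | CC(=O)/C(Cc1ccc(OCc2ccccc2)cc1)=C/CCc1cccc(OCc2ccccc2)c1 | intermediate
8 | dimethyl malonate | COC(=O)CC(=O)OC | starting material
9 | dimethyl 2-{4-[4-(benzyloxy)benzyl]-1-[3-(benzyloxy)phenyl]-5-oxohexan-3-yl}malonate (diastereomer mixture, not isolated) | COC(=O)C(C(=O)OC)C(CCc1cccc(OCc2ccccc2)c1)C(Cc1ccc(OCc2ccccc2)cc1)C(C)=O | intermediate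
10 | methyl 3-[4-(benzyloxy)benzyl]-2-{2-[3-(benzyloxy)phenyl]ethyl}-4,6-dioxocyclohexane-1-carboxylate (diastereomer mixture) | COC(=O)C1C(=O)CC(=O)C(Cc2ccc(OCc3ccccc3)cc2)C1CCc1cccc(OCc2ccccc2)c1 | intermediate
11 | methyl 3-[4-(benzyloxy)benzyl]-2-{2-[3-(benzyloxy)phenyl]ethyl}-5-bromo-4,6-dioxocyclohexane-1-carboxylate (diastereomer mixture, not isolated) | COC(=O)C1C(=O)C(Br)C(=O)C(Cc2ccc(OCc3ccccc3)cc2)C1CCc1cccc(OCc2ccccc2)c1 | intermediate
12 | methyl 5-[4-(benzyloxy)benzyl]-6-{2-[3-(benzyloxy)phenyl]ethyl}-2,4-dihydroxybenzoate | COC(=O)c1c(O)cc(O)c(Cc2ccc(OCc3ccccc3)cc2)c1CCc1cccc(OCc2ccccc2)c1 | intermediate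
13 | methyl 4-(benzyloxy)-5-[4-(benzyloxy)benzyl]-6-{2-[3-(benzyloxy)phenyl]ethyl}-2-hydroxybenzoate | COC(=O)c1c(O)cc(OCc2ccccc2)c(Cc2ccc(OCc3ccccc3)cc2)c1CCc1cccc(OCc2ccccc2)c1 | intermediate
14 | 4-(benzyloxy)-5-[4-(benzyloxy)benzyl]-6-{2-[3-(benzyloxy)phenyl]ethyl}-2-hydroxybenzoic acid (not isolated) | OC(=O)c1c(O)cc(OCc2ccccc2)c(Cc2ccc(OCc3ccccc3)cc2)c1CCc1cccc(OCc2ccccc2)c1 | intermediate
15 | 3-(benzyloxy)-4-[4-(benzyloxy)benzyl]-5-{2-[3-(benzyloxy)phenyl]ethyl}phenol | Oc1cc(OCc2ccccc2)c(Cc2ccc(OCc3ccccc3)cc2)c(CCc2cccc(OCc3ccccc3)c2)c1 | intermediate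
16 | 1-(benzyloxy)-2-[4-(benzyloxy)benzyl]-3-{2-[3-(benzyloxy)phenyl]ethyl}-5-methoxybenzene | COc1cc(OCc2ccccc2)c(Cc2ccc(OCc3ccccc3)cc2)c(CCc2cccc(OCc3ccccc3)c2)c1 | intermediate
17 | IN1159, 2-(4-hydroxybenzyl)-3-[2-(3-hydroxyphenyl)ethyl]-5-methoxyphenol | COc1cc(O)c(Cc2ccc(O)cc2)c(CCc2cccc(O)c2)c1 | target

Total step count: 9.
Longest linear sequence: 8 steps (step 1 or step 2, then steps 3 to 9).

Steps most likely to fail

Step 4. Conjugate addition to the crowded trisubstituted alkene may be slow or may revert. Base-induced deconjugation or self-condensation of the enone could then consume material before the ring closes.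
- The fallback sets out from 6 and 8 and rejoins the route at 9, and through it at 10. It makes the C1–C2 bond first, with donor and acceptor roles exchanged.
- Knoevenagel condensation of 6 with 8 (piperidine, AcOH, toluene, water removal) would give dimethyl 2-{3-[3-(benzyloxy)phenyl]propylidene}malonate F1, a much stronger acceptor.
- Claisen–Schmidt condensation of 4-(benzyloxy)benzaldehyde with acetone (aqueous NaOH) would give (E)-4-[4-(benzyloxy)phenyl]but-3-en-2-one F2.
- 1,4-Hydrosilylation of the latter with Et3SiH and catalytic RhCl(PPh3)3 would give the regiodefined enol ether (Z)-{4-[4-(benzyloxy)phenyl]but-2-en-2-yl}oxy(triethyl)silane F3.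
- A Sc(OTf)3-catalysed Mukaiyama–Michael addition of the enol ether to the alkylidene malonate (CH2Cl2, −78 °C to 0 °C, aqueous work-up) should deliver 9 as an isolable compound under non-equilibrating conditions.
- Treatment of 9 with NaOMe in MeOH then only has to effect the Claisen closure to 10.

Step 5. Electrophilic bromination may spill over to C4 of the newly formed resorcinol or to rings A and C. Benzyl ethers may also be lost through acid cleavage while HBr is present at 80 °C.
- The fallback sets out from 10 and rejoins at 12 by a halogen-free, acid-free dehydrogenation.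
- Double silylation (TMSOTf, Et3N, CH2Cl2, 0 °C) would give methyl 5-[4-(benzyloxy)benzyl]-6-{2-[3-(benzyloxy)phenyl]ethyl}-2,4-bis(trimethylsilyloxy)cyclohexa-1,3-diene-1-carboxylate F4. Regioisomeric dienes would converge.
- DDQ (toluene, 0 °C) abstracts hydride from C1–H to give a cation stabilised by both siloxy groups. Loss of the C2 proton then gives methyl 5-[4-(benzyloxy)benzyl]-6-{2-[3-(benzyloxy)phenyl]ethyl}-2,4-bis(trimethylsilyloxy)benzoate F5.
- Dilute HCl in THF removes the silyl groups to give 12.

Step 3. Addition of the hindered α-benzyl phosphonate anion may be sluggish, so that self-aldolisation of the aldehyde outruns olefination.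
- The fallback sets out from 6 and rejoins at 7. It builds the trisubstituted alkene by allylic arylation and leaves out 3.
- A Morita–Baylis–Hillman reaction of 6 with but-3-en-2-one (DABCO, THF, rt) would give 6-[3-(benzyloxy)phenyl]-4-hydroxy-3-methylidenehexan-2-one F6.
- Acetylation (Ac2O, pyridine, DMAP) would give 1-[3-(benzyloxy)phenyl]-4-methylidene-5-oxohexan-3-yl acetate F7.
- Pd(OAc)2-catalysed coupling with 4-(benzyloxy)phenylboronic acid (K2CO3, THF–MeOH) places the aryl group on the unsubstituted allyl terminus and shifts the double bond. This is the known SN2'-type arylation of such acetates, and it gives 7.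

Further compounds
F1 | step 4 | dimethyl 2-{3-[3-(benzyloxy)phenyl]propylidene}malonate | COC(=O)C(=CCCc1cccc(OCc2ccccc2)c1)C(=O)OC
F2 | step 4 | (E)-4-[4-(benzyloxy)phenyl]but-3-en-2-one | CC(=O)/C=C/c1ccc(OCc2ccccc2)cc1
F3 | step 4 | (Z)-{4-[4-(benzyloxy)phenyl]but-2-en-2-yl}oxy(triethyl)silane | C/C(O[Si](CC)(CC)CC)=C/Cc1ccc(OCc2ccccc2)cc1
F4 | step 5 | methyl 5-[4-(benzyloxy)benzyl]-6-{2-[3-(benzyloxy)phenyl]ethyl}-2,4-bis(trimethylsilyloxy)cyclohexa-1,3-diene-1-carboxylate (diastereomer mixture) | COC(=O)C1=C(O[Si](C)(C)C)C=C(O[Si](C)(C)C)C(Cc2ccc(OCc3ccccc3)cc2)C1CCc1cccc(OCc2ccccc2)c1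
F5 | step 5 | methyl 5-[4-(benzyloxy)benzyl]-6-{2-[3-(benzyloxy)phenyl]ethyl}-2,4-bis(trimethylsilyloxy)benzoate | COC(=O)c1c(O[Si](C)(C)C)cc(O[Si](C)(C)C)c(Cc2ccc(OCc3ccccc3)cc2)c1CCc1cccc(OCc2ccccc2)c1
F6 | step 3 | 6-[3-(benzyloxy)phenyl]-4-hydroxy-3-methylidenehexan-2-one (racemic) | CC(=O)C(=C)C(O)CCc1cccc(OCc2ccccc2)c1
F7 | step 3 | 1-[3-(benzyloxy)phenyl]-4-methylidene-5-oxohexan-3-yl acetate (racemic) | CC(=O)OC(CCc1cccc(OCc2ccccc2)c1)C(=C)C(C)=O
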